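The route disconnects rings A and B together, back to an acyclic epoxy-diene. The C3 oxygen next to quaternary C4, the methyl-bearing carbons C10 and C8, and the C8=C17 exocyclic methylene are read as start, relay and end of a titanocene-mediated epoxypolyene radical cascade. In one operation Cp2TiCl opens a (3R)-epoxide made by Sharpless epoxidation and forms C4–C5 (ring A), then C9–C10 (ring B). This relays C3 to C4, C5, C9 and C10 and stops regioselectively at the C8=C17 alkene. The precursor is the silyl-protected 13,14-epoxy-15-hydroxy derivative of (5E,9E)-farnesylacetone. Its methyl ketone later becomes the butenolide, and the liberated C3 hydroxyl takes the angelate.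

Key step: step 4

Remark: labdane numbering is used throughout, also for the acyclic precursors (C18 = equatorial CH2O carbon on C4, C19 = axial methyl on C4, C20 = methyl on C10, C17 = methylene carbon on C8, C13–C16 = lactone carbons); isomerically pure (5E,9E)-farnesylacetone is assumed to be purchasable.

Step 1
Reactants: 1 (5E,9E)-farnesylacetone [(5E,9E)-6,10,14-trimethylpentadeca-5,9,13-trien-2-one]
Product: 2 (5E,9E,13E)-15-hydroxy-6,10,14-trimethylpentadeca-5,9,13-trien-2-one
Conditions: SeO2 (0.2 equiv), t-BuOOH (2.5 equiv), salicylic acid (0.1 equiv), CH2Cl2, 0 °C to rt, stopped at partial conversion, 1 recovered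
Reagents that add atoms: tert-butyl hydroperoxide, CC(C)(C)OO (net source of the new oxygen, passed on by SeO2, O=[Se]=O)
Why: Riley allylic oxidation (ene reaction, then [2,3]-sigmatropic shift) should favour the most accessible terminal isopropylidene unit and oxidise only its (E)-methyl group, giving the (E)-allylic alcohol that the Sharpless epoxidation needs, with the ketone untouched at this temperature.

Step 2
Reactants: 2 (5E,9E,13E)-15-hydroxy-6,10,14-trimethylpentadeca-5,9,13-trien-2-one
Product: 3 (5E,9E)-12-[(2R,3R)-3-(hydroxymethyl)-3-methyloxiran-2-yl]-6,10-dimethyldodeca-5,9-dien-2-one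
Conditions: Ti(OiPr)4 (10 mol%), D-(−)-diethyl tartrate (12 mol%), anhydrous t-BuOOH (2 equiv), 4 Å molecular sieves, CH2Cl2, −20 °C
Reagents that add atoms: tert-butyl hydroperoxide, CC(C)(C)OO
Why: Sharpless asymmetric epoxidation is directed by the allylic hydroxyl, so the two remote alkenes and the ketone are left alone, and D-(−)-tartrate should give the (2R,3R)-oxirane, which sets C3 (R), the only stereocentre of the route made by a chiral catalyst.

Step 3
Reactants: 3 (5E,9E)-12-[(2R,3R)-3-(hydroxymethyl)-3-methyloxiran-2-yl]-6,10-dimethyldodeca-5,9-dien-2-one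
Product: 4 (5E,9E)-12-[(2R,3R)-3-(tert-butyldimethylsilyloxymethyl)-3-methyloxiran-2-yl]-6,10-dimethyldodeca-5,9-dien-2-one
Conditions: TBSCl, imidazole, CH2Cl2, 0 °C to rt
Reagents that add atoms: tert-butyldimethylsilyl chloride, CC(C)(C)[Si](C)(C)Cl
Why: Imidazole-promoted silylation of the primary alcohol masks O18, so that later only O3 can be acylated, and it gives C4 one clearly larger substituent for the cascade.

Step 4
Reactants: 4 (5E,9E)-12-[(2R,3R)-3-(tert-butyldimethylsilyloxymethyl)-3-methyloxiran-2-yl]-6,10-dimethyldodeca-5,9-dien-2-one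
Product: 6 (3R,4S,5S,9R,10S)-3-hydroxy-18-(tert-butyldimethylsilyloxy)-14,15-dinorlabd-8(17)-en-13-one, via chlorotitanocene alkoxide 5 (not isolated)
Conditions: Cp2TiCl2 (2.5 equiv), Mn dust (8 equiv), dry degassed THF, rt; green Cp2TiCl solution added slowly to 4 (0.01 M in THF), rt; dilute aq HCl quench
Reagents that add atoms: none
Why: Cp2TiCl (trivalent titanium, made from Cp2TiCl2 and Mn) binds the epoxide oxygen and cleaves the C4–O bond homolytically, so that C3 keeps its oxygen as a titanium alkoxide, the tertiary C4 radical adds to C5, the tertiary C10 radical so formed adds to C9, and the final tertiary C8 radical is taken up by a second Cp2TiCl and loses a C17 hydrogen as Cp2Ti(H)Cl to leave the C8=C17 methylene. The closest known reaction type is the titanocene-mediated reductive epoxide opening (Nugent–RajanBabu reagent) used as the trigger of epoxypolyprene cascade cyclizations under anhydrous conditions. Ring A closes 6-endo-trig (C4–C5) and ring B closes 6-endo-trig (C9–C10), in each case because attack at the CH end of a trisubstituted alkene gives a tertiary radical. C3 is untouched and its bulky equatorial OTiCp2Cl group fixes the chair–chair fold, the E geometry of C5=C10 gives the trans ring fusion (C5–H anti to C20), the E geometry of C8=C9 places the C9 side chain equatorial, and at the planar C4 radical the larger CH2OTBS group should take the equatorial site to avoid the axial C20 methyl, leaving C19 axial. The step needs regioselective opening (secured by tertiary over secondary radical stability), cyclization faster than capture of the C4 radical and loss of the neighbouring silyloxy group (secured by slow addition of Cp2TiCl and dilution), and exocyclic termination (secured by exclusion of water and the accessible C17 hydrogens). The side chain ends in a saturated methyl ketone, a poor radical acceptor, because a butenolide at this stage would trap the C8 radical in a 5-exo closure.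

Step 5
Reactants: 6 (3R,4S,5S,9R,10S)-3-hydroxy-18-(tert-butyldimethylsilyloxy)-14,15-dinorlabd-8(17)-en-13-one; 7 angelic acid [(Z)-2-methylbut-2-enoic acid]
Product: 9 (3R,4S,5S,9R,10S)-3-angeloyloxy-18-(tert-butyldimethylsilyloxy)-14,15-dinorlabd-8(17)-en-13-one, via angelic 2,4,6-trichlorobenzoic anhydride 8 (not isolated)
Conditions: 7 (3 equiv), 2,4,6-trichlorobenzoyl chloride (3 equiv), Et3N (6 equiv), toluene, rt; then 6, 80 °C, no nucleophilic catalyst
Reagents that add atoms: 2,4,6-trichlorobenzoyl chloride, O=C(Cl)c1c(Cl)cc(Cl)cc1Cl (its aroyl group stays in 8 only and is lost again before 9)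
Why: Yamaguchi-type mixed-anhydride esterification transfers the less hindered angeloyl group to the equatorial C3 hydroxyl, and leaving out a nucleophilic catalyst avoids the conjugate addition–elimination path that turns angelates into tiglates, so the Z geometry bought with 7 should be kept.

Step 6
Reactants: 9 (3R,4S,5S,9R,10S)-3-angeloyloxy-18-(tert-butyldimethylsilyloxy)-14,15-dinorlabd-8(17)-en-13-one
Product: 10 (3R,4S,5S,9R,10S)-3-angeloyloxy-18-(tert-butyldimethylsilyloxy)-13-(trimethylsilyloxy)-14,15-dinorlabda-8(17),13(16)-diene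
Conditions: LiN(iPr)2 (1.1 equiv), TMSCl (3 equiv, present from the start), THF, −78 °C; Et3N, pentane, cold aq NaHCO3
Reagents that add atoms: trimethylsilyl chloride, C[Si](C)(C)Cl
Why: Kinetic enolisation with internal silyl quench should remove a C16 methyl proton of the ketone, which is more acidic and more accessible than C12–H or any position of the hindered angelate.

Step 7
Reactants: 10 (3R,4S,5S,9R,10S)-3-angeloyloxy-18-(tert-butyldimethylsilyloxy)-13-(trimethylsilyloxy)-14,15-dinorlabda-8(17),13(16)-diene
Product: 12 (3R,4S,5S,9R,10S)-3-angeloyloxy-16-hydroxy-18-(tert-butyldimethylsilyloxy)-14,15-dinorlabd-8(17)-en-13-one, via 16-trimethylsilyloxy ketone 11 (not isolated)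
Conditions: mCPBA (1.0 equiv), NaHCO3, CH2Cl2, −20 °C; then citric acid, MeOH, rt
Reagents that add atoms: 3-chloroperoxybenzoic acid, O=C(OO)c1cccc(Cl)c1
Why: In this Rubottom oxidation the electron-rich silyl enol ether should be epoxidised much faster than the 1,1-disubstituted C8=C17 alkene or the electron-poor angelate alkene, silyl migration gives 11, and mild acidic methanolysis frees O16 without touching the TBS ether.

Step 8
Reactants: 12 (3R,4S,5S,9R,10S)-3-angeloyloxy-16-hydroxy-18-(tert-butyldimethylsilyloxy)-14,15-dinorlabd-8(17)-en-13-one; 13 (triphenylphosphoranylidene)ketene (Bestmann ylide)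
Product: 15 (3R,4S,5S,9R,10S)-3-angeloyloxy-18-(tert-butyldimethylsilyloxy)labda-8(17),13-dien-15,16-olide, via ester ylide 14 (not isolated)
Conditions: 13 (1.2 equiv), toluene, 90 °C
Reagents that add atoms: none
Why: The C16 hydroxyl adds to the ketene carbon of the Bestmann ylide to give the stabilised ester ylide 14, whose intramolecular Wittig reaction with the C13 ketone closes the five-membered lactone and places the C13=C14 alkene inside it.

Step 9
Reactants: 15 (3R,4S,5S,9R,10S)-3-angeloyloxy-18-(tert-butyldimethylsilyloxy)labda-8(17),13-dien-15,16-olide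
Product: 16 (3R,4S,5S,9R,10S)-3-angeloyloxy-18-hydroxylabda-8(17),13-dien-15,16-olide (target)
Conditions: HF·pyridine, pyridine, THF, 0 °C to rt
Reagents that add atoms: none
Why: Fluoride-mediated desilylation in a buffered, weakly acidic medium removes the TBS group without forming the free alkoxide that would start O3-to-O18 acyl migration, and it is too mild to move the C8=C17 alkene or isomerise the angelate.

Compound list
1 | (5E,9E)-farnesylacetone | CC(=O)CC/C=C(\C)CC/C=C(\C)CCC=C(C)C | starting material
2 | (5E,9E,13E)-15-hydroxy-6,10,14-trimethylpentadeca-5,9,13-trien-2-one | CC(=O)CC/C=C(\C)CC/C=C(\C)CC/C=C(\C)CO | intermediate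
3 | (5E,9E)-12-[(2R,3R)-3-(hydroxymethyl)-3-methyloxiran-2-yl]-6,10-dimethyldodeca-5,9-dien-2-one | CC(=O)CC/C=C(\C)CC/C=C(\C)CC[C@H]1O[C@]1(C)CO | intermediate
4 | TBS ether of 3 (cascade precursor) | CC(=O)CC/C=C(\C)CC/C=C(\C)CC[C@H]1O[C@]1(C)CO[Si](C)(C)C(C)(C)C | intermediate
5 | chlorotitanocene C3-alkoxide of 6 | C=C1CC[C@H]2[C@@](C)(CC[C@@H]([O-])[C@]2(C)CO[Si](C)(C)C(C)(C)C)[C@@H]1CCC(C)=O.[Ti+4].[Cl-].c1cc[cH-]c1.c1cc[cH-]c1 | intermediate
6 | (3R,4S,5S,9R,10S)-3-hydroxy-18-(tert-butyldimethylsilyloxy)-14,15-dinorlabd-8(17)-en-13-one (trans-decalin; O3, C18 and C11 equatorial; C19 and C20 axial on one face) | C=C1CC[C@H]2[C@@](C)(CC[C@@H](O)[C@]2(C)CO[Si](C)(C)C(C)(C)C)[C@@H]1CCC(C)=O | intermediate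
7 | angelic acid, (Z)-2-methylbut-2-enoic acid | C/C=C(/C)C(=O)O | starting material
8 | angelic 2,4,6-trichlorobenzoic anhydride | C/C=C(/C)C(=O)OC(=O)c1c(Cl)cc(Cl)cc1Cl | intermediate
9 | C3 angelate of 6 | C=C1CC[C@H]2[C@@](C)(CC[C@@H](OC(=O)/C(C)=C\C)[C@]2(C)CO[Si](C)(C)C(C)(C)C)[C@@H]1CCC(C)=O | intermediate
10 | terminal (C13=C16) trimethylsilyl enol ether of 9 | C=C1CC[C@H]2[C@@](C)(CC[C@@H](OC(=O)/C(C)=C\C)[C@]2(C)CO[Si](C)(C)C(C)(C)C)[C@@H]1CCC(=C)O[Si](C)(C)C | intermediate
11 | 16-trimethylsilyloxy derivative of ketone 9 | C=C1CC[C@H]2[C@@](C)(CC[C@@H](OC(=O)/C(C)=C\C)[C@]2(C)CO[Si](C)(C)C(C)(C)C)[C@@H]1CCC(=O)CO[Si](C)(C)C | intermediate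
12 | 16-hydroxy derivative of ketone 9 | C=C1CC[C@H]2[C@@](C)(CC[C@@H](OC(=O)/C(C)=C\C)[C@]2(C)CO[Si](C)(C)C(C)(C)C)[C@@H]1CCC(=O)CO | intermediate
13 | (triphenylphosphoranylidene)ketene | O=C=C=P(c1ccccc1)(c1ccccc1)c1ccccc1 | starting material
14 | O16 (triphenylphosphoranylidene)acetate of 12 | C=C1CC[C@H]2[C@@](C)(CC[C@@H](OC(=O)/C(C)=C\C)[C@]2(C)CO[Si](C)(C)C(C)(C)C)[C@@H]1CCC(=O)COC(=O)C=P(c1ccccc1)(c1ccccc1)c1ccccc1 | intermediate
15 | 18-O-TBS ether of the target | C=C1CC[C@H]2[C@@](C)(CC[C@@H](OC(=O)/C(C)=C\C)[C@]2(C)CO[Si](C)(C)C(C)(C)C)[C@@H]1CCC1=CC(=O)OC1 | intermediate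
16 | (3R,4S,5S,9R,10S)-3-angeloyloxy-18-hydroxylabda-8(17),13-dien-15,16-olide | C=C1CC[C@H]2[C@@](C)(CC[C@@H](OC(=O)/C(C)=C\C)[C@]2(C)CO)[C@@H]1CCC1=CC(=O)OC1 | target

Total step count: 9. Longest linear sequence: 9 steps (1 to 16); 7 and 13 are bought.

Steps most likely to fail

Step 4. Several processes may interfere.
- Facial control at the planar, freely rotating C4 radical may be incomplete.
- Trivalent titanium may capture the C4 radical early, with loss of the neighbouring silyloxy group.
- The C8 radical may add to the titanium-bound ketone.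

The fallback replaces the radical cascade by a polar, stereospecific one and sets out from 4. MeAlCl2 (2.2 equiv) in CH2Cl2 at −78 °C should open the epoxide with inversion at C4, in concert with attack by C5=C10. The CH2OTBS group, trans to the chain on the oxirane, is then carried into the equatorial site without any free rotation. C9–C10 closes ring B in the same chair–chair fold, the C8 cation is trapped by the ketone oxygen, and proton loss gives the tricyclic enol ether F1. Acylation with 8 as in step 5 gives its C3 angelate F2. Oxalic acid in wet THF opens the enol ether to the 8-hydroxy ketone F3. SOCl2 in pyridine/CH2Cl2 at low temperature then eliminates the equatorial C8 oxygen. Only the C17 hydrogens are antiperiplanar to that oxygen, so elimination goes toward C8=C17. The sequence comes back to the route at 9.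

Step 5. Acylation of the neopentyl-type C3 hydroxyl may be slow, and Z-to-E isomerisation of the activated angeloyl group may occur during prolonged heating. The fallback builds the Z alkene on an ester that is already in place and sets out from 6. Esterification with 2-[bis(2,2,2-trifluoroethoxy)phosphoryl]propanoic acid (N,N'-dicyclohexylcarbodiimide, DMAP, CH2Cl2) gives the phosphonopropionate ester F4. The epimers at its phosphorus-bearing carbon are of no consequence. Selective deprotonation of the phosphonate with KN(SiMe3)2 and 18-crown-6 in THF at −78 °C, then acetaldehyde (Still–Gennari olefination), should create the Z-trisubstituted enoate. The sequence comes back to the route at 9.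

Step 7. The peracid may also epoxidise the C8=C17 methylene, or the enol ether may be protodesilylated back to the ketone. The fallback avoids both the oxidant and the ylide and sets out from 10. NBS in THF at −78 °C gives the bromomethyl ketone F5. Displacement with diethylphosphonoacetic acid and K2CO3 in DMF gives the phosphonoacetate ester F6. An intramolecular Horner–Wadsworth–Emmons reaction (LiCl, DBU, MeCN) then closes the butenolide. The sequence comes back to the route at 15.

Further compounds
F1 | step 4 | tricyclic enol ether, 8,13-epoxy-3-hydroxy-18-(tert-butyldimethylsilyloxy)-14,15-dinorlabd-12-ene (configuration of 6 at C3, C4, C5, C9, C10; C8–O equatorial, C17 axial) | C[C@]12CC[C@H]3[C@@](C)(CC[C@@H](O)[C@]3(C)CO[Si](C)(C)C(C)(C)C)[C@@H]1CC=C(C)O2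
F2 | step 4 | C3 angelate of F1 | C[C@]12CC[C@H]3[C@@](C)(CC[C@@H](OC(=O)/C(C)=C\C)[C@]3(C)CO[Si](C)(C)C(C)(C)C)[C@@H]1CC=C(C)O2
F3 | step 4 | 3-angeloyloxy-8-hydroxy-18-(tert-butyldimethylsilyloxy)-14,15-dinorlabdan-13-one (C8–OH equatorial) | C[C@]1(O)CC[C@H]2[C@@](C)(CC[C@@H](OC(=O)/C(C)=C\C)[C@]2(C)CO[Si](C)(C)C(C)(C)C)[C@@H]1CCC(C)=O
F4 | step 5 | C3 2-[bis(2,2,2-trifluoroethoxy)phosphoryl]propanoate of 6 | C=C1CC[C@H]2[C@@](C)(CC[C@@H](OC(=O)C(C)P(=O)(OCC(F)(F)F)OCC(F)(F)F)[C@]2(C)CO[Si](C)(C)C(C)(C)C)[C@@H]1CCC(C)=O
F5 | step 7 | 16-bromo derivative of ketone 9 | C=C1CC[C@H]2[C@@](C)(CC[C@@H](OC(=O)/C(C)=C\C)[C@]2(C)CO[Si](C)(C)C(C)(C)C)[C@@H]1CCC(=O)CBr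
F6 | step 7 | O16 (diethoxyphosphoryl)acetate of 12 | C=C1CC[C@H]2[C@@](C)(CC[C@@H](OC(=O)/C(C)=C\C)[C@]2(C)CO[Si](C)(C)C(C)(C)C)[C@@H]1CCC(=O)COC(=O)CP(=O)(OCC)OCC
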